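At 4.0 min you want the left-handed product in these flasks, which differ in their catalyst.

| flask | left-handed substrate | right-handed substrate | gas | catalyst | remark | time |
|---|---|---|---|---|---|---|
| Friday's | 0.052 M | 0.052 M | 2.8 mM (held) | 0.11 mM | run made earlier |  |
| Wednesday's | 0.052 M | 0.052 M | 2.8 mM (held) | 1.2 mM | run made earlier |  |
| teal | 0.052 M | 0.052 M | 2.8 mM (held) | 1.5 mM |  | 4.0 min |
| red | 0.052 M | 0.052 M | 2.8 mM (held) | 0.12 mM |  | 4.0 min |
| grey | 0.052 M | 0.052 M | 2.8 mM (held) | 0.34 mM |  | 4.0 min |
| violet | 0.052 M | 0.052 M | 2.8 mM (held) | 0.25 mM |  | 4.0 min |

| run | time / min | left-handed product / % | left-handed substrate / % |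
|---|---|---|---|
| Friday's | 0.250 | 0.5 | 49.4 |
| Friday's | 0.417 | 1.4 | 49.1 |
| Friday's | 0.833 | 1.8 | 47.8 |
| Friday's | 1.33 | 3.3 | 46.8 |
| Friday's | 3.00 | 6.7 | 43.6 |
| Wednesday's | 0.250 | 2.9 | 46.9 |
| Wednesday's | 0.667 | 8.3 | 41.8 |
| Wednesday's | 1.33 | 16.7 | 33.9 |
| Wednesday's | 2.00 | 23.5 | 26.9 |
| Wednesday's | 3.00 | 31.7 | 18.8 |

(readings scatter by 0.3 percentage points)

- the flasks by amount of left-handed product, in percent of the left-handed substrate and right-handed substrate together charged, highest first, at 4.0 min (teal / red / grey / violet)
- the amount of left-handed product, in percent of the left-handed substrate and right-handed substrate together charged of the flask you put first, at 4.0 min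
- the amount of left-handed product, in percent of the left-handed substrate and right-handed substrate together charged of the flask you put last, at 4.0 min

- catalyst is single-handed; left-handed substrate and right-handed substrate are mirror images of each other, charged as a racemate, each of them at the stated concentration
- at the start none of the gas is in solution

Write x for the left-handed product as a fraction of both substrates charged; the racemate caps it at 0.5. Write L for the negative logarithm of the share of left-handed substrate remaining: 0.144 in Friday's last reading, 1.01 in Wednesday's.

From above: Friday's run, scaled first-order by catalyst times time, gives teal 46.3%. From below: Wednesday's flask had less catalyst than teal, and its last fractional fall of left-handed substrate, continued one more minute, gives 37.4%.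

Friday's scaling promises Wednesday 39.6%, but the reading is lower, 31.7%. So I charge time twice:

t = x/M + D·L/c

Here c is the catalyst, D the catalyst-time per unit of L, and M the gas ceiling, the rate of x if gas supply were the rate-limiting step: 0.254 min⁻¹, with D = 2.09 mM·min. Both are readings, with their scatter.

Putting each bound into the gas term narrows teal to 39.5% to 41.8%. The same for red gives 9.32% to 10.3%.

The forecast, “I read this as gas supply limiting”, gives teal > grey > violet > red, with 41% inside my teal bracket and 9.1% just below my red one.

The flasks give teal > grey > violet > red, with teal 40.3% and red 9.66%, each inside my bracket.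

partner + catalyst + left-handed substrate → catalyst + left-handed product (k = 3000 M⁻² s⁻¹); partner + catalyst + right-handed substrate → catalyst + right-handed product (k = 1100 M⁻² s⁻¹); gas ⇌ partner, rate k3*(csat - [partner]) (kL = 0.220 s⁻¹); partner → decomposed reagent (k = 2.40 × 10⁻⁴ s⁻¹); partner → decomposition product (k = 5.80 × 10⁻⁶ s⁻¹) Now take teal read earlier, with 19.8% left-handed product at 1.50 min. The gas term prices that at 0.779 min, the catalyst term at 0.703 min, together 1.48 min. Beside it stand 8.44% of right-handed product.

All runs stem from a simulated flask on assumed constants.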